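The numbers in the tables were computed with made-up constants; the scatter is artificial.

The trap is to take the first reading of other mono adduct, 47% at 0.250 d in the beta run, as the share of the charge that took that route, for by then it is already being used up.

- beta: starting material 1.3 M; coupling partner 2 equiv; run made earlier
- flask: starting material 0.95 M; coupling partner 2.00 equiv; time 4.0 d

- beta (time / d: starting material / %, first product / %, other mono adduct / %): 0.250: 3, 4, 47; 0.833: 1, 0, 27; 1.67: 0, 3, 18; 2.50: 0, 0, 11; 3.00: 1, 1, 7

(each reading ± 1.5 percentage points)

- the earlier runs were read with a standard deviation of 1.5 percentage points
- steps under discussion: starting material + coupling partner -> first product; starting material + coupling partner -> other mono adduct; coupling partner + first product -> bis adduct; coupling partner + other mono adduct -> bis adduct; first product -> over-reaction product; starting material <-> dormant form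

1. the starting material standing at 4.0 d, as a percentage of the starting material charged
2. the first product standing at 4.0 d, as a percentage of the starting material charged
3. the other mono adduct standing at 4.0 d, as a percentage of the starting material charged
4. the bis adduct standing at 4.0 d, as a percentage of the starting material charged

*Which balance do you write?* That of the starting material, the limiting reagent, charged against 2.00 equiv of coupling partner. The beta run read 3% of it at 0.250 d, so from then on the balance runs mainly over the products.

*How fast does the other mono adduct fall in that run?* It goes from 47% to 7% between 0.250 d and 3.00 d, which reads as 0.692 /d, with [coupling partner] averaged over that span.

*So what share took that route?* Running that fall back to the start gives 55.9%. I call this the branch share, the part of the starting material that couples to other mono adduct and not to first product; it is a selectivity, read from the readings.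

*And this flask at 4.0 d?* The second coupling goes with [coupling partner], which at equal equivalents stands in proportion to the charge. The fall therefore becomes 0.506 /d, and my reckoning leaves 7.38% other mono adduct.

*Now the weak spot: what about bis adduct?* The balance gives 48.5% by this route. The other 44.1% I reckon as passing through first product, but the beta run read neither bis adduct nor over-reaction product, so how that part divides stays open, and my estimate for bis adduct is the figure by this route plus an unknown share from first product.

The forecast, holding that “the first product mostly leaks to the over-reaction product”, gave 0.5% starting material, 1% first product, 8% other mono adduct and 52% bis adduct.

The flask gives 0% starting material, 0% first product, 8.20% other mono adduct and 54.5% bis adduct.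

    starting material + coupling partner → first product (k = 1.40 × 10⁻⁴ /M/s)
    starting material + coupling partner → other mono adduct (k = 2.00 × 10⁻⁴ /M/s)
    coupling partner + first product → bis adduct (k = 1.30 × 10⁻⁵ /M/s)
    coupling partner + other mono adduct → bis adduct (k = 1.00 × 10⁻⁵ /M/s)
    first product → over-reaction product (k = 1.30 × 10⁻⁴ /s)
    starting material ⇌ dormant form (K = 0.250, k = 4.30 × 10⁻⁵ /s)

Against my 7.38%, the flask holds 8.20% other mono adduct. Its over-reaction product stands at 36.7% by 0.400 d and at 37.3% at 4.00 d. The branch share less the computed other mono adduct gives 47.7%, and the bis adduct stands 6.8 percentage points above that.

A neighbouring flask has 0.800 equiv of coupling partner, so there the partner is the smaller reagent; counting each equivalent as a first coupling, the branch share gives 44.7% other mono adduct. Computed at 4.00 d, that flask holds 44.3% of it, with 2.10% bis adduct and partner at 0% of its own charge.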